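**Assumption:** the SMILES decodes to the trans-(3R,4R) lactone (numbering O1, C2 carbonyl, C3, C4, C5). Where a compound is carried as a mixture at the one epimerisable carbon, that centre is left undefined in its SMILES.

## Retrosynthetic overview

1. Target 14 ⇐ methylenedioxy lactone 12, by selective BCl3 opening of the O–CH2–O bridge in the last step; the catechol stays masked until then.
2. Lactone 12 ⇐ succinate 9, by imide-to-CH2OH reduction, lactonisation onto the tert-butyl ester and base equilibration of C3 to trans. This is the only ring formed; both arenes are bought.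
3. Succinate 9 ⇐ the C3–C4 bond, by oxidative heterocoupling of two enolates: the imide enolate is oxidised to an electrophilic α-carbonyl radical (an enolonium equivalent) and captured by an ester enolate. C4 is fixed by an Evans auxiliary.
4. Imide 4 ⇐ 3-(1,3-benzodioxol-5-yl)propanoic acid 1 + (S)-4-benzyloxazolidin-2-one 2; ester 6 ⇐ 3-(3,4-dimethoxyphenyl)propanoic acid 5.

## Route

Step 1
Reactants: 1 3-(1,3-benzodioxol-5-yl)propanoic acid; 2 (S)-4-benzyl-1,3-oxazolidin-2-one
Product: 4 (4S)-3-[3-(1,3-benzodioxol-5-yl)propanoyl]-4-benzyl-1,3-oxazolidin-2-one, via mixed pivalic anhydride 3 (not isolated)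
Conditions: PivCl (1.1 equiv), Et3N (2.5 equiv), THF, −20 °C, 1 h; then LiCl (1.1 equiv), 2 (1.0 equiv), −20 °C → rt
Reagents that add atoms: pivaloyl chloride, CC(C)(C)C(=O)Cl (its atoms are held in 3 only; none remain in 4)
Why: Mixed-anhydride N-acylation, in which the LiCl/Et3N-activated oxazolidinone attacks the unhindered acyl carbon of the pivalic anhydride; the auxiliary stereocentre is untouched.

Step 2
Reactants: 5 3-(3,4-dimethoxyphenyl)propanoic acid
Product: 6 tert-butyl 3-(3,4-dimethoxyphenyl)propanoate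
Conditions: tert-butyl 2,2,2-trichloroacetimidate (2.0 equiv), CH2Cl2/cyclohexane, rt, 16 h (no added acid)
Reagents that add atoms: tert-butyl 2,2,2-trichloroacetimidate, CC(C)(C)OC(=N)C(Cl)(Cl)Cl
Why: Imidate esterification, in which the carboxylic acid protonates the imidate and takes up the tert-butyl group as trichloroacetamide leaves; without a Lewis acid the electron-rich arene is not tert-butylated.

Step 3
Reactants: 4 (4S)-3-[3-(1,3-benzodioxol-5-yl)propanoyl]-4-benzyl-1,3-oxazolidin-2-one; 6 tert-butyl 3-(3,4-dimethoxyphenyl)propanoate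
Product: 9 tert-butyl (2RS,3R)-3-(1,3-benzodioxol-5-ylmethyl)-4-[(4S)-4-benzyl-2-oxo-1,3-oxazolidin-3-yl]-2-(3,4-dimethoxybenzyl)-4-oxobutanoate, via lithium imide enolate 7 (not isolated), via lithium ester enolate 8 (not isolated)
Conditions: 4 (1.0 equiv), 6 (1.5 equiv), LiN(iPr)2 (2.6 equiv), THF, −78 °C, 30 min; then Fe(acac)3 (iron tris(acetylacetonate), 2.6 equiv), −78 °C → rt; SiO2 chromatography (removes homodimers and any 3S diastereomers)
Reagents that add atoms: lithium diisopropylamide, [Li+].CC(C)[N-]C(C)C (lithium held in 7 and 8 only; none remains in 9)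
Why: Oxidative enolate heterocoupling of the Baran type, in which trivalent iron oxidises the chelated Z-imide enolate 7 to an electrophilic α-imidyl radical (a one-electron enolonium equivalent) that is captured by ester enolate 8 and oxidised once more, so two normally nucleophilic α-carbons are joined; the benzyl group of the (S)-auxiliary shields one face as in Evans alkylations and sets the imide α-carbon as R (the future C4), while the ester α-carbon forms as a mixture that step 4 corrects.

Step 4
Reactants: 9 tert-butyl (2RS,3R)-3-(1,3-benzodioxol-5-ylmethyl)-4-[(4S)-4-benzyl-2-oxo-1,3-oxazolidin-3-yl]-2-(3,4-dimethoxybenzyl)-4-oxobutanoate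
Product: 12 (3R,4R)-4-(1,3-benzodioxol-5-ylmethyl)-3-(3,4-dimethoxybenzyl)dihydrofuran-2(3H)-one, via hydroxy ester 10 (not isolated), via lactone epimer mixture 11 (not isolated)
Conditions: LiBH4 (2.0 equiv), MeOH (2.0 equiv), THF, 0 °C, aq. NH4Cl work-up; then TsOH·H2O (0.2 equiv), PhMe, 80 °C; then DBU (1.5 equiv), PhMe, 80 °C; chromatography (auxiliary 2 recovered)
Reagents that add atoms: none
Why: Reductive auxiliary removal, acid-catalysed lactonisation and base epimerisation, in which hydride attacks the exocyclic imide carbonyl and spares the tert-butyl ester, the primary alcohol then closes the γ-lactone with loss of isobutene, and DBU equilibrates the enolisable C3 to the thermodynamically favoured trans (3R) arrangement next to C4, which carries no acidic hydrogen and stays R.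

Step 5
Reactants: 12 (3R,4R)-4-(1,3-benzodioxol-5-ylmethyl)-3-(3,4-dimethoxybenzyl)dihydrofuran-2(3H)-one
Product: 14 (3R,4R)-4-(3,4-dihydroxybenzyl)-3-(3,4-dimethoxybenzyl)dihydrofuran-2(3H)-one, via chloromethyl ether dichloroborinate 13 (not isolated)
Conditions: BCl3 (3.0 equiv, 1 M in CH2Cl2), CH2Cl2, −78 → 0 °C; then H2O, 0 °C → rt, work-up under N2
Reagents that add atoms: boron trichloride, ClB(Cl)Cl (its atoms are held in 13 only; none remain in 14)
Why: Lewis-acid acetal cleavage, in which BCl3 complexes an oxygen of the methylenedioxy bridge and chloride opens the activated O–CH2–O carbon much faster than it attacks the aryl methyl ethers or the lactone, and water then hydrolyses the borinate and chloromethyl ether to the catechol; no stereocentre is involved and the cold, non-basic conditions leave C3 alone.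

## Compound list

1 | 3-(1,3-benzodioxol-5-yl)propanoic acid | OC(=O)CCc1ccc2OCOc2c1 | starting material
2 | (S)-4-benzyl-1,3-oxazolidin-2-one | O=C1N[C@@H](Cc2ccccc2)CO1 | starting material
3 | 3-(1,3-benzodioxol-5-yl)propanoic pivalic anhydride | CC(C)(C)C(=O)OC(=O)CCc1ccc2OCOc2c1 | intermediate
4 | (4S)-3-[3-(1,3-benzodioxol-5-yl)propanoyl]-4-benzyl-1,3-oxazolidin-2-one | O=C(CCc1ccc2OCOc2c1)N1[C@@H](Cc2ccccc2)COC1=O | intermediate
5 | 3-(3,4-dimethoxyphenyl)propanoic acid | COc1ccc(CCC(=O)O)cc1OC | starting material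
6 | tert-butyl 3-(3,4-dimethoxyphenyl)propanoate | COc1ccc(CCC(=O)OC(C)(C)C)cc1OC | intermediate
7 | lithium (Z)-enolate of imide 4 | [Li+].[O-]/C(=C\Cc1ccc2OCOc2c1)N1[C@@H](Cc2ccccc2)COC1=O | intermediate
8 | lithium enolate of ester 6 (geometry not defined) | [Li+].[O-]C(OC(C)(C)C)=CCc1ccc(OC)c(OC)c1 | intermediate
9 | tert-butyl (2RS,3R)-3-(1,3-benzodioxol-5-ylmethyl)-4-[(4S)-4-benzyl-2-oxo-1,3-oxazolidin-3-yl]-2-(3,4-dimethoxybenzyl)-4-oxobutanoate (C2 epimer mixture) | CC(C)(C)OC(=O)C(Cc1ccc(OC)c(OC)c1)[C@@H](Cc1ccc2OCOc2c1)C(=O)N1[C@@H](Cc2ccccc2)COC1=O | intermediate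
10 | tert-butyl (2RS,3R)-3-(1,3-benzodioxol-5-ylmethyl)-2-(3,4-dimethoxybenzyl)-4-hydroxybutanoate (C2 epimer mixture) | CC(C)(C)OC(=O)C(Cc1ccc(OC)c(OC)c1)[C@@H](Cc1ccc2OCOc2c1)CO | intermediate
11 | (3RS,4R)-4-(1,3-benzodioxol-5-ylmethyl)-3-(3,4-dimethoxybenzyl)dihydrofuran-2(3H)-one (cis/trans mixture) | COc1ccc(CC2C(=O)OC[C@@H]2Cc2ccc3OCOc3c2)cc1OC | intermediate
12 | (3R,4R)-4-(1,3-benzodioxol-5-ylmethyl)-3-(3,4-dimethoxybenzyl)dihydrofuran-2(3H)-one (trans) | COc1ccc(C[C@H]2C(=O)OC[C@@H]2Cc2ccc3OCOc3c2)cc1OC | intermediate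
13 | (3R,4R)-4-[3-(chloromethoxy)-4-(dichloroboryloxy)benzyl]-3-(3,4-dimethoxybenzyl)dihydrofuran-2(3H)-one (regiochemistry of bridge opening drawn one way; both converge) | COc1ccc(C[C@H]2C(=O)OC[C@@H]2Cc2ccc(OB(Cl)Cl)c(OCCl)c2)cc1OC | intermediate
14 | (3R,4R)-4-(3,4-dihydroxybenzyl)-3-(3,4-dimethoxybenzyl)dihydrofuran-2(3H)-one | COc1ccc(C[C@H]2C(=O)OC[C@@H]2Cc2ccc(O)c(O)c2)cc1OC | target

## Step count and risk

Total steps: 5. Longest linear sequence: 4 (steps 1, 3, 4, 5); step 2 is a one-step side branch.

Steps most likely to fail: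

**Step 3 (oxidative heterocoupling).** The risks are homodimers, a modest yield and incomplete facial control at the imide carbon. The fallback sets out from 6 and comes back at 9, and uses a two-electron enolonium equivalent instead of the oxidant. Ester 6 is hydroxylated through its potassium enolate (KN(SiMe3)2, then 3-phenyl-2-(phenylsulfonyl)oxaziridine, THF, −78 °C) to tert-butyl (2RS)-3-(3,4-dimethoxyphenyl)-2-hydroxypropanoate F1. Tf2O and 2,6-lutidine in CH2Cl2 at −78 °C convert it into tert-butyl (2RS)-3-(3,4-dimethoxyphenyl)-2-(trifluoromethylsulfonyloxy)propanoate F2. Enolate 7, made from 4 alone with LiN(SiMe3)2 in THF at −78 °C, displaces the triflate by SN2 under the same auxiliary control and gives 9. The racemic triflate is acceptable because that carbon is equilibrated in step 4.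

**Step 5 (BCl3 unmasking).** The risks are partial O-demethylation of the veratryl ring and a sluggish hydrolysis of 13. The fallback sets out from 12 and comes back at 14, and is oxidative instead of Lewis-acidic. Pb(OAc)4 (lead tetraacetate, 1.5 equiv) in benzene at 60 °C acetoxylates the O–CH2–O carbon to give (3R,4R)-4-[(2-acetoxy-1,3-benzodioxol-5-yl)methyl]-3-(3,4-dimethoxybenzyl)dihydrofuran-2(3H)-one F4 (epimers at the acetal carbon). AcOH/H2O/THF at rt hydrolyses this orthoester-type acetal through the catechol monoformate to 14; the methyl ethers cannot react under these conditions.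

**Step 4 (reduction, lactonisation, epimerisation).** The risk is hydride attack at the endocyclic carbamate carbonyl of the hindered, α-branched imide. The fallback sets out from 9 and comes back at 10, and separates auxiliary removal from reduction. LiOH/H2O2 in THF/H2O at 0 °C cleaves the exocyclic acyl bond selectively and gives (2R,3RS)-2-(1,3-benzodioxol-5-ylmethyl)-4-tert-butoxy-3-(3,4-dimethoxybenzyl)-4-oxobutanoic acid F3. BH3·SMe2 in THF at 0 °C reduces the free acid in the presence of the tert-butyl ester to hydroxy ester 10, which is lactonised and epimerised as in step 4.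

## Further compounds

F1 | step 3 | tert-butyl (2RS)-3-(3,4-dimethoxyphenyl)-2-hydroxypropanoate | COc1ccc(CC(O)C(=O)OC(C)(C)C)cc1OC
F2 | step 3 | tert-butyl (2RS)-3-(3,4-dimethoxyphenyl)-2-(trifluoromethylsulfonyloxy)propanoate | COc1ccc(CC(OS(=O)(=O)C(F)(F)F)C(=O)OC(C)(C)C)cc1OC
F3 | step 4 | (2R,3RS)-2-(1,3-benzodioxol-5-ylmethyl)-4-tert-butoxy-3-(3,4-dimethoxybenzyl)-4-oxobutanoic acid | CC(C)(C)OC(=O)C(Cc1ccc(OC)c(OC)c1)[C@@H](Cc1ccc2OCOc2c1)C(=O)O
F4 | step 5 | (3R,4R)-4-[(2-acetoxy-1,3-benzodioxol-5-yl)methyl]-3-(3,4-dimethoxybenzyl)dihydrofuran-2(3H)-one | COc1ccc(C[C@H]2C(=O)OC[C@@H]2Cc2ccc3OC(OC(C)=O)Oc3c2)cc1OC
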